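Stop asking which flask runs fastest, and ask where target crests. Your hunch is zeta, the hottest, but target is a way station, so heat can carry it past its best. I count everything as fractions of the charge.

| flask | substrate | temperature | time |
|---|---|---|---|
| gamma | 0.050 M | 70 °C | 1.0 min |
| zeta | 0.050 M | 100 °C | 1.0 min |
| eta | 0.050 M | 85 °C | 1.0 min |

- the flask with the highest amount of target, in percent of the substrate charged ("all alike" if they lie within 1.5 percentage points) (gamma / zeta / eta / all alike)
- final target, as a percentage of the substrate charged, in gamma
- final target, as a percentage of the substrate charged, in zeta
- final target, as a percentage of the substrate charged, in eta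

    substrate ⇌ target (K1 = 1.8, k1 = 0.055 s⁻¹, Ea1 = 86.0 kJ mol⁻¹, ΔH1 = −7.00 kJ mol⁻¹)
    substrate ⇌ isomer of the product A (K2 = 2.1, k2 = 0.031 s⁻¹, Ea2 = 96.0 kJ mol⁻¹, ΔH2 = 21.0 kJ mol⁻¹)
    target ⇌ isomer of the product B (K3 = 3.0, k3 = 0.022 s⁻¹, Ea3 = 90.0 kJ mol⁻¹, ΔH3 = −12.0 kJ mol⁻¹)
    (constants at 100 °C)

- all constants are for 100 °C and move with temperature by the activation energies and enthalpies

1. I start from the end state, and zeta is the flask whose constants I have as given. With substrate as one part, target holds 1.8 parts, isomer of the product A 2.1, and isomer of the product B 5.40. So at equilibrium in zeta target holds 0.175 of the charge. Any excess of target over that in zeta is kinetic against thermodynamic control, and it has to drain away.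

2. Next comes the pace in eta. In eta, substrate and target relax by their own step alone with a half-life of 0.445 min, faster than target and isomer of the product B by their own step alone at 1.38 min. As rates these are 1.56 min⁻¹ for filling and 0.503 min⁻¹ for draining.

3. I treat these as two stages in series. The crest time, the moment when filling and draining of target balance, is the logarithm of their ratio divided by their difference: 1.07 min. This is rough, since each stage is taken by itself.

4. From gamma to zeta the filling step speeds up by a factor of 11 and the draining step by 13. I assume eta lies midway on that scale and scale both rates by the square root of the first factor. Zeta then crests near 0.319 min, well before the reading. Gamma crests near 3.60 min, well after it. I commit to eta, but my reckoning stops at the order and gives no percentages for the asked time.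

The forecast names eta, with 21.3% in gamma, 23% in zeta and 33.5% in eta, on the ground that “the middle temperature ends highest”.

The simulation gives eta, with 21.3% in gamma, 23.1% in zeta and 35.0% in eta. Eta leads zeta by 12 percentage points, against a margin of 1.5 points, and stands 1.5 points above the forecast. At 1.00 min, eta still makes target 1.17 times faster than it uses it up, each step taken net, and that reading lies short of the reckoned crest time of 1.07 min. The neighbour is eta read at 2.5 min, which is 2.34 crest times and past the reckoned crest. So I expect less target there than in eta at the asked time. It reads 28.7%.

The constants used here are made up; no experiment stands behind them.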